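Ochre is the earlier run nearest to our flask: it has the same free monomer and twice the transfer agent.

| setting | grey | red | ochre | flask |
|---|---|---|---|---|
| free monomer | 0.050 M | 0.20 M | 0.10 M | 0.10 M |
| transfer agent | 3 mM | 3 mM | 6 mM | 3.00 mM |
| pre-initiator | 5 mol% | 5 mol% | 5 mol% | 5 mol% |
| remark | run made earlier | run made earlier | run made earlier |  |
| time |  |  |  | 6.0 d |

| run | time / d | monomer in chains / % | free monomer / % |
|---|---|---|---|
| grey | 1.04 | 28.7 | 71.8 |
| grey | 2.08 | 55.5 | 46.2 |
| grey | 3.00 | 68.5 | 29.6 |
| grey | 4.00 | 79.7 | 20.7 |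
| grey | 5.00 | 83.7 | 15.6 |
| red | 1.04 | 60.3 | 37.5 |
| red | 2.08 | 92.0 | 7.9 |
| red | 3.00 | 98.7 | 1.1 |
| red | 4.00 | 96.9 | 0.8 |
| red | 5.00 | 98.9 | 0 |
| ochre | 0.417 | 12.6 | 88.5 |
| ochre | 0.833 | 30.2 | 70.5 |
| ochre | 1.25 | 43.3 | 57.6 |
| ochre | 2.50 | 67.8 | 30.3 |
| ochre | 5.00 | 86.4 | 12.3 |

(standard deviation of a reading: 1 percentage point)

- average number of monomer units in a chain (chains begun, living or dead) at 6.0 d
- part of the free monomer that has reacted at 6.0 d

- the average divides the monomer in chains by the number of chains begun, living and dead together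
- the earlier runs do not show the number of chains; that part of a forecast is a guess

At first the runs seem to disagree. Ochre holds twice the free monomer of grey and twice its transfer agent, yet at 5.00 d it keeps 12.3% of its charge against grey's 15.6%. Red, with 0.20 M charged and the transfer agent of grey, keeps 7.9% at 2.08 d, where grey keeps 46.2%.

But pre-initiator is charged as a loading on the monomer, so we count r, pre-initiator charged over transfer agent charged: 0.833 in grey, 0.833 in ochre, 3.33 in red. Grey and ochre share it, and red's is higher.

Let F be the natural log of charge over free monomer left; in a pseudo-first-order loss it climbs straight with time. Ochre's last reading gives φ = 0.503 d⁻¹, the climb per day and per unit ratio, F divided by r and by time. Red at 2.08 d gives 0.366 d⁻¹, which is lower, so φ is rough.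

For the flask r = 1.67, so we reckon F = 5.03 at 6.0 d, and c = 99.3%. The readings show no chain count, so we reckon no dp.

The forecast gives dp 17, and c 96%, which is lower than our c, holding that “the rate seems to track the initiator-to-transfer-agent ratio”.

The flask gives dp 24.1 and c 99.1%.

    free monomer + initiator → living end + monomer in chains (k = 9.10 L mol⁻¹ h⁻¹)
    free monomer + living end → monomer in chains + living end, rate k2*[living end]*[free monomer] (k = 64.0 L mol⁻¹ h⁻¹)
    living end + transfer agent → dead chain (kL = 21.0 L mol⁻¹ h⁻¹)
    living end + free monomer → dead end (k = 0.940 L mol⁻¹ h⁻¹)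
    pre-initiator → initiator (k = 0.0170 h⁻¹)

The flask keeps 0.86% of its free monomer, so its φ is 0.476 d⁻¹, against the 0.503 d⁻¹ read from ochre. The neighbouring flask, charged with 0.0012 M of transfer agent, has r = 4.17. Ochre's φ then gives F = 12.6. That neighbour keeps 0.025%, which is F = 8.29, below the reckoned value, though its c is >99.9%. Its average chain holds 29.3 monomer units.

The readings are simulated for substances that don't exist, and the scatter is random.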